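**Retrosynthetic overview** (side-chain atoms are called C1 to C12 as in a farnesyl chain, C1 = OCH2)
1. Target ⇒ acetonide hydrolysis (last step) and a Mitsunobu C1–O7 ether bond ⇒ 5,7-dihydroxycoumarin + a C15 allylic alcohol.
2. C11 carbinol ⇒ methyl ester + 2 MeMgBr. C8–C9 bond ⇒ new nickel/photoredox decarboxylative allylation of an allyl ester; the C9 radical is trapped trans to the C10 substituent on the dioxolane, which sets C9 (R).
3. Allyl ester ⇒ half-ester of dimethyl D-tartrate acetonide (C9–C11, source of the C10 (S) centre) + (2E,6E)-8-hydroxygeranyl silyl ether (C1–C8, both E alkenes, from geraniol).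
4. Rings: none is formed. The coumarin bicycle is bought intact; the dioxolane comes with the tartrate and is opened in the last step.

Assumption: short-lived species (radicals, metal-bound allyl groups, activated acyl and oxyphosphonium species) are explained in the Why lines and carry no number; the isolable in-flask ketone of the Grignard step is numbered.
Assumption: dimethyl 2,3-O-isopropylidene-D-tartrate, geraniol and 5,7-dihydroxycoumarin are catalogue compounds.

**Step 1**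
Reactants: 1 dimethyl (4S,5S)-2,2-dimethyl-1,3-dioxolane-4,5-dicarboxylate (dimethyl D-tartrate acetonide)
Product: 2 (4S,5S)-5-(methoxycarbonyl)-2,2-dimethyl-1,3-dioxolane-4-carboxylic acid
Conditions: KOH (1.0 equiv), MeOH, 0 °C to rt; then 1 M HCl to pH 3, EtOAc
Reagents that add atoms: potassium hydroxide, [K+].[OH-] (its oxygen becomes the acid OH)
Why: Monosaponification of a C2-symmetric diester (ester hydrolysis); the first carboxylate formed deactivates the second ester, and no stereocentre is touched.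

**Step 2**
Reactants: 3 geraniol, (2E)-3,7-dimethylocta-2,6-dien-1-ol
Product: 4 tert-butyl{[(2E)-3,7-dimethylocta-2,6-dien-1-yl]oxy}diphenylsilane (geranyl TBDPS ether)
Conditions: TBDPSCl (1.05 equiv), imidazole (2 equiv), CH2Cl2, 0 °C to rt
Reagents that add atoms: tert-butyl(chloro)diphenylsilane, CC(C)(C)[Si](Cl)(c1ccccc1)c1ccccc1
Why: Imidazole-promoted silyl ether formation; O1 is masked as a group that zerovalent nickel does not ionise in step 5.

**Step 3**
Reactants: 4 tert-butyl{[(2E)-3,7-dimethylocta-2,6-dien-1-yl]oxy}diphenylsilane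
Product: 5 (2E,6E)-8-{[tert-butyl(diphenyl)silyl]oxy}-2,6-dimethylocta-2,6-dien-1-ol (8-hydroxygeranyl silyl ether)
Conditions: SeO2 (0.2 equiv), t-BuOOH (70% aq., 3 equiv), salicylic acid (0.1 equiv), CH2Cl2, 0 °C to rt
Reagents that add atoms: selenium dioxide, O=[Se]=O (oxygen carrier); tert-butyl hydroperoxide, CC(C)(C)OO (terminal oxidant)
Why: SeO2-catalysed allylic oxidation (ene reaction, then [2,3]-sigmatropic shift) attacks the E-methyl of the more electron-rich terminal alkene and gives the E allylic alcohol; the 2,3-alkene is deactivated by the allylic silyloxy group.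

**Step 4**
Reactants: 2 (4S,5S)-5-(methoxycarbonyl)-2,2-dimethyl-1,3-dioxolane-4-carboxylic acid; 5 (2E,6E)-8-{[tert-butyl(diphenyl)silyl]oxy}-2,6-dimethylocta-2,6-dien-1-ol
Product: 6 4-[(2E,6E)-8-{[tert-butyl(diphenyl)silyl]oxy}-2,6-dimethylocta-2,6-dien-1-yl] 5-methyl (4S,5S)-2,2-dimethyl-1,3-dioxolane-4,5-dicarboxylate (mixed allyl methyl diester)
Conditions: DCC (1.2 equiv), DMAP (0.1 equiv), CH2Cl2, 0 °C to rt
Reagents that add atoms: none
Why: Steglich esterification joins the two fragments; the C10 centre (α to the methyl ester) is not activated and stays S, and the C9 centre is erased in step 5.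

**Step 5**
Reactants: 6 4-[(2E,6E)-8-{[tert-butyl(diphenyl)silyl]oxy}-2,6-dimethylocta-2,6-dien-1-yl] 5-methyl (4S,5S)-2,2-dimethyl-1,3-dioxolane-4,5-dicarboxylate
Product: 7 methyl (4S,5R)-5-[(2E,6E)-8-{[tert-butyl(diphenyl)silyl]oxy}-2,6-dimethylocta-2,6-dien-1-yl]-2,2-dimethyl-1,3-dioxolane-4-carboxylate (C8–C9 coupled trans-dioxolane)
Conditions: Ni(cod)2 (10 mol%), 4,4'-di-tert-butyl-2,2'-bipyridine (12 mol%), [Ir(dF(CF3)ppy)2(dtbbpy)]PF6 (2 mol%), degassed MeCN (0.05 M), 450 nm LEDs, 25 °C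
Reagents that add atoms: none
Why: Proposed new method: nickel/photoredox decarboxylative allylation of an allyl α-alkoxy ester. Zerovalent nickel–bipyridine ionises the allylic C8–O bond of 6 (the α-alkoxy carboxylate is a good leaving group, the allyl silyl ether at C1 is not ionised) to a syn-η3-allyl divalent nickel carboxylate; the photoexcited trivalent iridium complex (about +1.2 V vs SCE) oxidises the released carboxylate, which loses CO2 to give the 1,3-dioxolan-4-yl radical at C9; this radical is captured by the allylnickel species on the ring face anti to the neighbouring CO2Me group, and C(sp3)–C(sp3) reductive elimination from trivalent nickel at the unsubstituted allyl terminus C8 gives the linear product with the 6E geometry of the syn-allyl ligand and the trans (9R) configuration; the divalent iridium formed in the oxidation returns monovalent nickel to the zerovalent state, so the step is redox-neutral and needs no base. Closest known reaction types: palladium/photoredox decarboxylative allylation of allyl esters of α-amino and arylacetic acids, and nickel/photoredox decarboxylative cross-coupling of α-oxy acids; the trans preference of this tartrate-derived radical is known from nickel-catalysed couplings of its redox-active esters. New here are the α,β-dioxygenated carboxylate, the 2-methyl-substituted trisubstituted allyl partner and the use of the ring to set a stereocentre.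

**Step 6**
Reactants: 7 methyl (4S,5R)-5-[(2E,6E)-8-{[tert-butyl(diphenyl)silyl]oxy}-2,6-dimethylocta-2,6-dien-1-yl]-2,2-dimethyl-1,3-dioxolane-4-carboxylate
Product: 9 2-[(4S,5R)-5-[(2E,6E)-8-{[tert-butyl(diphenyl)silyl]oxy}-2,6-dimethylocta-2,6-dien-1-yl]-2,2-dimethyl-1,3-dioxolan-4-yl]propan-2-ol, via methyl ketone 8 (not isolated)
Conditions: MeMgBr (3 equiv), THF, −20 to 0 °C; then H2O
Reagents that add atoms: methylmagnesium bromide, C[Mg]Br (two methyl groups)
Why: Double Grignard addition to the α-alkoxy ester through ketone 8 builds the C11 tertiary carbinol; addition outruns enolisation so C10 keeps its configuration, and the silyl ether, acetonide and alkenes are inert.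

**Step 7**
Reactants: 9 2-[(4S,5R)-5-[(2E,6E)-8-{[tert-butyl(diphenyl)silyl]oxy}-2,6-dimethylocta-2,6-dien-1-yl]-2,2-dimethyl-1,3-dioxolan-4-yl]propan-2-ol
Product: 10 (2E,6E)-8-[(4R,5S)-5-(2-hydroxypropan-2-yl)-2,2-dimethyl-1,3-dioxolan-4-yl]-3,7-dimethylocta-2,6-dien-1-ol
Conditions: Bu4NF (1.2 equiv), THF, 0 °C to rt; then H2O
Reagents that add atoms: none
Why: Fluoride-mediated desilylation frees the primary allylic alcohol; the acetonide and the tertiary alcohol are untouched.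

**Step 8**
Reactants: 10 (2E,6E)-8-[(4R,5S)-5-(2-hydroxypropan-2-yl)-2,2-dimethyl-1,3-dioxolan-4-yl]-3,7-dimethylocta-2,6-dien-1-ol; 11 5,7-dihydroxy-2H-chromen-2-one (5,7-dihydroxycoumarin, 1.5 equiv)
Product: 12 5-hydroxy-7-{[(2E,6E)-8-[(4R,5S)-5-(2-hydroxypropan-2-yl)-2,2-dimethyl-1,3-dioxolan-4-yl]-3,7-dimethylocta-2,6-dien-1-yl]oxy}-2H-chromen-2-one
Conditions: PPh3 (1.3 equiv), DIAD (1.3 equiv, slow addition), THF, 0 °C to rt
Reagents that add atoms: none
Why: Mitsunobu etherification; the 7-OH (para to the carbon that carries the vinylogous lactone carbonyl, the more acidic and less hindered phenol) is alkylated by SN2 at the primary allylic carbon with the 2E geometry kept; the tertiary alcohol does not react and excess 11 suppresses the bis-ether.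

**Step 9**
Reactants: 12 5-hydroxy-7-{[(2E,6E)-8-[(4R,5S)-5-(2-hydroxypropan-2-yl)-2,2-dimethyl-1,3-dioxolan-4-yl]-3,7-dimethylocta-2,6-dien-1-yl]oxy}-2H-chromen-2-one
Product: 13 5-hydroxy-7-{[(2E,6E,9R,10S)-9,10,11-trihydroxy-3,7,11-trimethyldodeca-2,6-dien-1-yl]oxy}-2H-chromen-2-one (target)
Conditions: AcOH/H2O/THF (3:1:1), 40 °C
Reagents that add atoms: none
Why: Mild acid hydrolysis of the isopropylidene acetal releases the 9,10-diol without breaking a C9–O or C10–O bond, so both centres are retained; the aryl allyl ether, lactone and alkenes tolerate the weak acid.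

**Compound list**
1 | dimethyl (4S,5S)-2,2-dimethyl-1,3-dioxolane-4,5-dicarboxylate | COC(=O)[C@H]1OC(C)(C)O[C@@H]1C(=O)OC | starting material
2 | (4S,5S)-5-(methoxycarbonyl)-2,2-dimethyl-1,3-dioxolane-4-carboxylic acid | COC(=O)[C@H]1OC(C)(C)O[C@@H]1C(=O)O | intermediate
3 | geraniol, (2E)-3,7-dimethylocta-2,6-dien-1-ol | CC(C)=CCC/C(C)=C/CO | starting material
4 | tert-butyl{[(2E)-3,7-dimethylocta-2,6-dien-1-yl]oxy}diphenylsilane | CC(C)=CCC/C(C)=C/CO[Si](c1ccccc1)(c1ccccc1)C(C)(C)C | intermediate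
5 | (2E,6E)-8-{[tert-butyl(diphenyl)silyl]oxy}-2,6-dimethylocta-2,6-dien-1-ol | OC/C(C)=C/CC/C(C)=C/CO[Si](c1ccccc1)(c1ccccc1)C(C)(C)C | intermediate
6 | 4-[(2E,6E)-8-{[tert-butyl(diphenyl)silyl]oxy}-2,6-dimethylocta-2,6-dien-1-yl] 5-methyl (4S,5S)-2,2-dimethyl-1,3-dioxolane-4,5-dicarboxylate | COC(=O)[C@H]1OC(C)(C)O[C@@H]1C(=O)OC/C(C)=C/CC/C(C)=C/CO[Si](c1ccccc1)(c1ccccc1)C(C)(C)C | intermediate
7 | methyl (4S,5R)-5-[(2E,6E)-8-{[tert-butyl(diphenyl)silyl]oxy}-2,6-dimethylocta-2,6-dien-1-yl]-2,2-dimethyl-1,3-dioxolane-4-carboxylate | COC(=O)[C@H]1OC(C)(C)O[C@@H]1C/C(C)=C/CC/C(C)=C/CO[Si](c1ccccc1)(c1ccccc1)C(C)(C)C | intermediate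
8 | 1-[(4S,5R)-5-[(2E,6E)-8-{[tert-butyl(diphenyl)silyl]oxy}-2,6-dimethylocta-2,6-dien-1-yl]-2,2-dimethyl-1,3-dioxolan-4-yl]ethan-1-one (methyl ketone, not isolated, step 6) | CC(=O)[C@H]1OC(C)(C)O[C@@H]1C/C(C)=C/CC/C(C)=C/CO[Si](c1ccccc1)(c1ccccc1)C(C)(C)C | intermediate
9 | 2-[(4S,5R)-5-[(2E,6E)-8-{[tert-butyl(diphenyl)silyl]oxy}-2,6-dimethylocta-2,6-dien-1-yl]-2,2-dimethyl-1,3-dioxolan-4-yl]propan-2-ol | CC(C)(O)[C@H]1OC(C)(C)O[C@@H]1C/C(C)=C/CC/C(C)=C/CO[Si](c1ccccc1)(c1ccccc1)C(C)(C)C | intermediate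
10 | (2E,6E)-8-[(4R,5S)-5-(2-hydroxypropan-2-yl)-2,2-dimethyl-1,3-dioxolan-4-yl]-3,7-dimethylocta-2,6-dien-1-ol | CC(C)(O)[C@H]1OC(C)(C)O[C@@H]1C/C(C)=C/CC/C(C)=C/CO | intermediate
11 | 5,7-dihydroxy-2H-chromen-2-one (5,7-dihydroxycoumarin) | O=c1ccc2c(O)cc(O)cc2o1 | starting material
12 | 5-hydroxy-7-{[(2E,6E)-8-[(4R,5S)-5-(2-hydroxypropan-2-yl)-2,2-dimethyl-1,3-dioxolan-4-yl]-3,7-dimethylocta-2,6-dien-1-yl]oxy}-2H-chromen-2-one | CC(C)(O)[C@H]1OC(C)(C)O[C@@H]1C/C(C)=C/CC/C(C)=C/COc1cc(O)c2ccc(=O)oc2c1 | intermediate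
13 | 5-hydroxy-7-{[(2E,6E,9R,10S)-9,10,11-trihydroxy-3,7,11-trimethyldodeca-2,6-dien-1-yl]oxy}-2H-chromen-2-one | C/C(=C\COc1cc(O)c2ccc(=O)oc2c1)CC/C=C(\C)C[C@@H](O)[C@H](O)C(C)(C)O | target

**Step count and risks**
Total: 9 steps. Longest linear sequence: 8 steps (steps 2 to 9, from geraniol 3); the tartrate branch (step 1) joins at step 4.

Most likely to fail:

(a) Step 5, the proposed new reaction. Possible failures are protodecarboxylation or allyl dimer instead of cross-coupling, attack at the substituted allyl terminus, loss of the 6E geometry through the anti-allyl form, or a low trans:cis ratio. The fallback uses known chemistry only, sets out from 2 and comes back to the route at 10. It keeps the carboxyl carbon of 2 as C8 and builds both trisubstituted alkenes by zirconium-catalysed carboalumination, whose syn addition fixes the E geometry. The acid of 2 is reduced chemoselectively with BH3·SMe2 (THF, 0 °C) to methyl (4S,5R)-5-(hydroxymethyl)-2,2-dimethyl-1,3-dioxolane-4-carboxylate F1. MeMgBr (4 equiv, THF, 0 °C) converts the ester into the diol 2-[(4S,5R)-5-(hydroxymethyl)-2,2-dimethyl-1,3-dioxolan-4-yl]propan-2-ol F2. Selective sulfonylation of the primary hydroxyl (TsCl, pyridine, 0 °C) gives [(4R,5S)-5-(2-hydroxypropan-2-yl)-2,2-dimethyl-1,3-dioxolan-4-yl]methyl 4-methylbenzenesulfonate F3, and SN2 displacement with LiC≡CH·H2NCH2CH2NH2 in DMSO gives the alkyne 2-[(4S,5R)-2,2-dimethyl-5-(prop-2-yn-1-yl)-1,3-dioxolan-4-yl]propan-2-ol F4. Negishi carboalumination (Me3Al, Cp2ZrCl2, CH2Cl2) followed by I2 gives the alkenyl iodide 2-[(4S,5R)-5-[(2E)-3-iodo-2-methylprop-2-en-1-yl]-2,2-dimethyl-1,3-dioxolan-4-yl]propan-2-ol F5. Commercial (4-bromobut-1-yn-1-yl)trimethylsilane and zinc dust (LiCl, THF) give bromo[4-(trimethylsilyl)but-3-yn-1-yl]zinc F6, and Negishi coupling of F5 with F6 (Pd(PPh3)4, THF, rt) gives 2-[(4S,5R)-2,2-dimethyl-5-[(2E)-2-methyl-7-(trimethylsilyl)hept-2-en-6-yn-1-yl]-1,3-dioxolan-4-yl]propan-2-ol F7. K2CO3 in MeOH removes the silyl group to give 2-[(4S,5R)-2,2-dimethyl-5-[(2E)-2-methylhept-2-en-6-yn-1-yl]-1,3-dioxolan-4-yl]propan-2-ol F8. A second carboalumination (Me3Al, Cp2ZrCl2), conversion into the alanate with n-BuLi and trapping with paraformaldehyde gives 10, and steps 8 and 9 follow unchanged.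

(b) Step 8, the regioselective Mitsunobu reaction. Etherification at O5 or at both phenols would give inseparable or wasteful mixtures. The fallback sets out from 11 (with 10 as partner) and comes back at 12. Both phenols are acetylated (Ac2O, pyridine) to 2-oxo-2H-chromene-5,7-diyl diacetate F9. The more electrophilic and less hindered 7-acetate is removed selectively (imidazole, MeOH, 0 °C) to give 7-hydroxy-2-oxo-2H-chromen-5-yl acetate F10. Mitsunobu reaction of F10 with 10 (PPh3, DIAD, THF) can then occur only at O7 and gives 7-{[(2E,6E)-8-[(4R,5S)-5-(2-hydroxypropan-2-yl)-2,2-dimethyl-1,3-dioxolan-4-yl]-3,7-dimethylocta-2,6-dien-1-yl]oxy}-2-oxo-2H-chromen-5-yl acetate F11. K2CO3 (0.2 equiv) in MeOH at 0 °C cleaves the aryl acetate to give 12.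

(c) Step 3, the SeO2 oxidation. Over-oxidation to the enal and incomplete conversion usually hold the yield near one half. The fallback sets out from 4 and comes back at 5. mCPBA (CH2Cl2, 0 °C) epoxidises the electron-rich terminal alkene to racemic tert-butyl{[(2E)-5-(3,3-dimethyloxiran-2-yl)-3-methylpent-2-en-1-yl]oxy}diphenylsilane F12. H5IO6 (THF/H2O, 0 °C) cleaves the epoxide to (4E)-6-{[tert-butyl(diphenyl)silyl]oxy}-4-methylhex-4-enal F13. Wittig olefination with the stabilised ylide Ph3P=C(CH3)CO2Et (CH2Cl2, rt, E-selective) gives ethyl (2E,6E)-8-{[tert-butyl(diphenyl)silyl]oxy}-2,6-dimethylocta-2,6-dienoate F14, and i-Bu2AlH (CH2Cl2, −78 °C) reduces the ester to 5.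

**Further compounds**
F1 | step 5 | methyl (4S,5R)-5-(hydroxymethyl)-2,2-dimethyl-1,3-dioxolane-4-carboxylate | COC(=O)[C@H]1OC(C)(C)O[C@@H]1CO
F2 | step 5 | 2-[(4S,5R)-5-(hydroxymethyl)-2,2-dimethyl-1,3-dioxolan-4-yl]propan-2-ol | CC(C)(O)[C@H]1OC(C)(C)O[C@@H]1CO
F3 | step 5 | [(4R,5S)-5-(2-hydroxypropan-2-yl)-2,2-dimethyl-1,3-dioxolan-4-yl]methyl 4-methylbenzenesulfonate | CC(C)(O)[C@H]1OC(C)(C)O[C@@H]1COS(=O)(=O)c1ccc(C)cc1
F4 | step 5 | 2-[(4S,5R)-2,2-dimethyl-5-(prop-2-yn-1-yl)-1,3-dioxolan-4-yl]propan-2-ol | CC(C)(O)[C@H]1OC(C)(C)O[C@@H]1CC#C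
F5 | step 5 | 2-[(4S,5R)-5-[(2E)-3-iodo-2-methylprop-2-en-1-yl]-2,2-dimethyl-1,3-dioxolan-4-yl]propan-2-ol | CC(C)(O)[C@H]1OC(C)(C)O[C@@H]1C/C(C)=C/I
F6 | step 5 | bromo[4-(trimethylsilyl)but-3-yn-1-yl]zinc | C[Si](C)(C)C#CCC[Zn]Br
F7 | step 5 | 2-[(4S,5R)-2,2-dimethyl-5-[(2E)-2-methyl-7-(trimethylsilyl)hept-2-en-6-yn-1-yl]-1,3-dioxolan-4-yl]propan-2-ol | CC(C)(O)[C@H]1OC(C)(C)O[C@@H]1C/C(C)=C/CCC#C[Si](C)(C)C
F8 | step 5 | 2-[(4S,5R)-2,2-dimethyl-5-[(2E)-2-methylhept-2-en-6-yn-1-yl]-1,3-dioxolan-4-yl]propan-2-ol | CC(C)(O)[C@H]1OC(C)(C)O[C@@H]1C/C(C)=C/CCC#C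
F9 | step 8 | 2-oxo-2H-chromene-5,7-diyl diacetate | CC(=O)Oc1cc(OC(C)=O)c2ccc(=O)oc2c1
F10 | step 8 | 7-hydroxy-2-oxo-2H-chromen-5-yl acetate | CC(=O)Oc1cc(O)cc2oc(=O)ccc12
F11 | step 8 | 7-{[(2E,6E)-8-[(4R,5S)-5-(2-hydroxypropan-2-yl)-2,2-dimethyl-1,3-dioxolan-4-yl]-3,7-dimethylocta-2,6-dien-1-yl]oxy}-2-oxo-2H-chromen-5-yl acetate | CC(C)(O)[C@H]1OC(C)(C)O[C@@H]1C/C(C)=C/CC/C(C)=C/COc1cc(OC(C)=O)c2ccc(=O)oc2c1
F12 | step 3 | tert-butyl{[(2E)-5-(3,3-dimethyloxiran-2-yl)-3-methylpent-2-en-1-yl]oxy}diphenylsilane (racemic at the epoxide carbon) | CC1(C)OC1CC/C(C)=C/CO[Si](c1ccccc1)(c1ccccc1)C(C)(C)C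
F13 | step 3 | (4E)-6-{[tert-butyl(diphenyl)silyl]oxy}-4-methylhex-4-enal | O=CCC/C(C)=C/CO[Si](c1ccccc1)(c1ccccc1)C(C)(C)C
F14 | step 3 | ethyl (2E,6E)-8-{[tert-butyl(diphenyl)silyl]oxy}-2,6-dimethylocta-2,6-dienoate | CCOC(=O)/C(C)=C/CC/C(C)=C/CO[Si](c1ccccc1)(c1ccccc1)C(C)(C)C
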